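**Retrosynthetic overview**

- Feature: in ring C the C1' carbinol oxygen and the C4' oxygen are 1,4-related across the unsubstituted C5'–C6' pair, and C4'–C3'–C2'–C1' carries the carbon chain and oxygen pattern of (S)-malic acid (used as its commercial C4-reduced lactone 7). A cyclopropanol at C4' is therefore a masked C6' homoenolate for a C1' ketone.
- Ring C (formed last): C1'–C6' bond by strain-release homoenolate addition onto the C1' ketone of a trans-2-acyl-2,3-dihydrobenzofuran.
- Ring B: O1–C2 and C2–C3 by [4+1] annulation of a malate-derived ammonium ylide with the ring A o-quinone methide; ring A is bought as dihydroconiferyl alcohol.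
- After ring C: debenzylation, hydroxyl-directed reduction at C4' (trans to C3'-OH), boronate-masked O-methylation at C4', desilylation.

Key step: step 11

Assumption: one of the two alkaloids, quinidine or quinine, will favour the (2S,3R) series in step 10, and that one is used.

Shorthand: DHB = the (2S,3R)-7-methoxy-3-[(triisopropylsilyloxy)methyl]-5-[3-(triisopropylsilyloxy)propyl]-2,3-dihydro-1-benzofuran-2-yl group; ring C atoms are C1'–C6'.

**Route**

Step 1
Reactants: 1 dihydroconiferyl alcohol
Product: 3 2-methoxy-4-[3-(triisopropylsilyloxy)propyl]phenol, via bis-TIPS ether 2 (not isolated)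
Conditions: TIPSCl (2.3 equiv), imidazole, DMF, rt; then K2CO3, MeOH, 40 °C
Reagents that add atoms: triisopropylsilyl chloride, CC(C)[Si](Cl)(C(C)C)C(C)C
Why: Corey-type silylation covers both hydroxyls, and base-mediated methanolysis then cleaves only the aryl silyl ether, because a phenoxide is a far better leaving group than an alkoxide.

Step 2
Reactants: 3 2-methoxy-4-[3-(triisopropylsilyloxy)propyl]phenol; 4 (triisopropylsilyloxy)acetaldehyde
Product: 5 rac-2-[1-hydroxy-2-(triisopropylsilyloxy)ethyl]-6-methoxy-4-[3-(triisopropylsilyloxy)propyl]phenol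
Conditions: EtMgBr (1.0 equiv), Et2O, 0 °C; solvent change to CH2Cl2; 4, rt; then H2O
Reagents that add atoms: none
Why: Casiraghi ortho-hydroxyalkylation, in which the aldehyde bound to the magnesium phenoxide is delivered to the only free ortho position (para is blocked); the new carbinol centre is racemic and is erased in step 10.

Step 3
Reactants: 5 rac-salicyl alcohol
Product: 6 rac-2-methoxy-6-[1-(4-methylphenylsulfonyl)-2-(triisopropylsilyloxy)ethyl]-4-[3-(triisopropylsilyloxy)propyl]phenol
Conditions: p-TolSO2H (2 equiv), CH2Cl2, rt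
Reagents that add atoms: p-toluenesulfinic acid, Cc1ccc(cc1)S(=O)O
Why: The acid ionises the o-hydroxybenzylic alcohol to the protonated o-quinone methide, which the soft sulfinate traps at sulfur (SN1-type sulfone formation) to give a storable o-quinone methide precursor.

Step 4
Reactants: 7 (S)-α-hydroxy-γ-butyrolactone
Product: 8 (3S)-3-(benzyloxy)oxolan-2-one
Conditions: BnBr, Ag2O, CH2Cl2, rt, dark
Reagents that add atoms: benzyl bromide, BrCc1ccccc1
Why: Silver-oxide-mediated Williamson benzylation runs without a strong base, so the lactone stays closed and the α-stereocentre is not epimerised.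

Step 5
Reactants: 8 (3S)-3-(benzyloxy)oxolan-2-one
Product: 9 1-[(1S)-1-(benzyloxy)-3-hydroxypropyl]cyclopropan-1-ol
Conditions: EtMgBr (3 equiv, slow addition), Ti(OiPr)4 (0.3 equiv), THF, 0 °C to rt; then H2O
Reagents that add atoms: ethylmagnesium bromide, CC[Mg]Br
Why: Kulinkovich cyclopropanation, in which the titanacyclopropane formed from EtMgBr and Ti(OiPr)4 adds twice to the lactone carbonyl and frees the primary alkoxide; the benzyloxy-bearing centre is not involved.

Step 6
Reactants: 9 1-[(1S)-1-(benzyloxy)-3-hydroxypropyl]cyclopropan-1-ol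
Product: 10 (S)-bis(triethylsilyl) ether of 9
Conditions: TESOTf (2.4 equiv), 2,6-lutidine, CH2Cl2, −78 to 0 °C
Reagents that add atoms: triethylsilyl triflate, CC[Si](CC)(CC)OS(=O)(=O)C(F)(F)F
Why: Silyl triflate with a hindered base silylates the primary alcohol and the tertiary cyclopropanol alike, and the cyclopropanol is thereby turned into the siloxycyclopropane needed in step 11.

Step 7
Reactants: 10 bis(triethylsilyl) ether
Product: 11 (3S)-3-(benzyloxy)-3-[1-(triethylsilyloxy)cyclopropyl]propanal
Conditions: (COCl)2, DMSO, CH2Cl2, −78 to −30 °C; Et3N, −78 °C to rt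
Reagents that add atoms: none
Why: Swern oxidation applied directly to a primary triethylsilyl ether, where activated DMSO displaces the unhindered primary silyl group as Et3SiCl and the alkoxysulfonium ion collapses to the aldehyde, while the hindered tertiary silyl ether is left.

Step 8
Reactants: 11 aldehyde
Product: 12 (4S)-4-(benzyloxy)-1-chloro-4-[1-(triethylsilyloxy)cyclopropyl]butan-2-ol (both C2 epimers)
Conditions: ICH2Cl, MeLi·LiBr (slow addition), THF, −78 °C; AcOH, −78 °C
Reagents that add atoms: chloroiodomethane, ClCI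
Why: Chloromethyllithium, generated by iodine–lithium exchange in the presence of the aldehyde, adds to the carbonyl faster than it decomposes (Barbier-type carbenoid addition); the new carbinol centre is removed in step 9.

Step 9
Reactants: 12 chlorohydrin
Product: 13 (4S)-4-(benzyloxy)-1-chloro-4-[1-(triethylsilyloxy)cyclopropyl]butan-2-one
Conditions: Dess–Martin periodinane, NaHCO3, CH2Cl2, 0 °C to rt
Reagents that add atoms: none
Why: Dess–Martin oxidation under buffered, near-neutral conditions gives the α-chloroketone without touching the siloxycyclopropane or eliminating the β-benzyloxy group.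

Step 10
Reactants: 13 chloromethyl ketone; 14 quinidine or quinine; 6 sulfone
Product: 17 (3S)-3-(benzyloxy)-1-DHB-3-[1-(triethylsilyloxy)cyclopropyl]propan-1-one, via cinchona ammonium salt 15 (not isolated), via o-quinone methide 16 (not isolated)
Conditions: 13, quinidine or quinine (whichever delivers the (2S,3R) dihydrobenzofuran), NaI (cat.), MeCN, 40 °C; evaporate; then 6, Cs2CO3 (2.5 equiv), CH2Cl2, 0 °C to rt
Reagents that add atoms: none
Why: The quinuclidine nitrogen is alkylated by the α-chloroketone; Cs2CO3 then forms the ammonium ylide and, by 1,4-elimination of sulfinate from 6, the o-quinone methide, and conjugate addition of the ylide carbon to the exocyclic carbon followed by 5-exo-tet displacement of the alkaloid by the phenoxide closes ring B ([4+1] annulation of an ammonium ylide); the trans C2/C3 relation is the thermodynamic one at the epimerisable C2, the C3 face is chosen by the chiral alkaloid leaving group, and any (2R,3S) isomer is a diastereomer through C3' and is removed by chromatography.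

Step 11
Reactants: 17 trans-2-acyl dihydrobenzofuran with C3' benzyloxy and C4' siloxycyclopropane
Product: 19 (2S,4S)-2-(benzyloxy)-4-DHB-4-hydroxycyclohexan-1-one (ring C numbering: 1'S,3'S), via trichlorotitanium homoenolate 18 (not isolated)
Conditions: TiCl4 (2.5 equiv), CH2Cl2, −78 to −30 °C; pH 7 buffer
Reagents that add atoms: none
Why: Proposed new method: TiCl4 should cleave a C4'–CH2 bond of the siloxycyclopropane with loss of Et3SiCl to give the β-trichlorotitanio ketone 18 (the two ring CH2 groups are equivalent, so only one homoenolate can form), and its C6'–Ti bond then adds to the C1' carbonyl; the closest known reactions are intermolecular additions of titanium and zinc homoenolates, made from siloxycyclopropanes or cyclopropanols, to aldehydes and ketones. Ring C closes in the 6-exo-trig mode through a chair, and the intramolecular setting plus the activated α-aryloxy ketone should offset the low reactivity that trichlorotitanium homoenolates show toward ketones. The new C1' centre is controlled by a six-membered chelate in which titanium bridges the C1' carbonyl oxygen and the C3' benzyl ether oxygen, so that both oxygens are axial on the forming chair and the dihydrobenzofuranyl group is equatorial, which gives the 1',3'-cis ketol (1'S); polar Felkin–Anh control from C2 (C2–O1 anti to the incoming carbon) selects the same face. The step needs titanium to attack the strained, donor-substituted cyclopropane in preference to two primary TIPS ethers, a benzyl ether and a β-alkoxy ketone; the low temperature and the absence of base and of any single-electron reductant (no β-elimination of benzyl alcohol, no C2–O1 cleavage) should secure this.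

Step 12
Reactants: 19 ring C ketol
Product: 20 (2S,4S)-4-DHB-2,4-dihydroxycyclohexan-1-one
Conditions: H2 (1 atm), Pd(OH)2/C, EtOAc, rt
Reagents that add atoms: none
Why: Hydrogenolysis of the benzyl ether over palladium under neutral conditions leaves the aryl ethers, silyl ethers and ketone alone and does not epimerise the α-ketol centre C3'.

Step 13
Reactants: 20 α-hydroxy ketone
Product: 21 (1S,3S,4S)-1-DHB-cyclohexane-1,3,4-triol
Conditions: Me4NBH(OAc)3, MeCN/AcOH, −30 to 0 °C
Reagents that add atoms: none
Why: Saksena–Evans hydroxyl-directed reduction, in which the C3' hydroxyl (and the cis C1' hydroxyl on the same face) exchanges onto boron and delivers hydride to that face, so the C4' hydroxyl forms trans to C3'-OH (4'S); the benzyl ether was removed first because external hydrides attack 2-alkoxycyclohexanones anti to the alkoxy group and give the cis isomer.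

Step 14
Reactants: 21 triol
Product: 24 bis-TIPS ether of the target, via phenylboronate 22 (not isolated), via O-methyl phenylboronate 23 (not isolated)
Conditions: PhB(OH)2, toluene, 4 Å MS, rt; then MeOTf, 2,6-di-tert-butyl-4-methylpyridine, CH2Cl2, 0 °C to rt; then pinacol, MeOH
Reagents that add atoms: methyl triflate, COS(=O)(=O)C(F)(F)F
Why: Phenylboronic acid condenses with the cis-1,3-diol (C1'-OH and C3'-OH, both axial) to a six-membered boronate, so only the C4' hydroxyl is free for O-methylation with MeOTf and a hindered base (transient boronate protection), and transesterification with pinacol then releases the diol.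

Step 15
Reactants: 24 bis-TIPS ether
Product: 25 target
Conditions: TBAF, THF, rt
Reagents that add atoms: none
Why: Fluoride-mediated desilylation cleaves both primary TIPS ethers, and no other group in the molecule reacts.

**Compound list**

1 | dihydroconiferyl alcohol | COc1cc(CCCO)ccc1O | starting material
2 | bis-TIPS ether of 1 | COc1cc(CCCO[Si](C(C)C)(C(C)C)C(C)C)ccc1O[Si](C(C)C)(C(C)C)C(C)C | intermediate
3 | 2-methoxy-4-[3-(triisopropylsilyloxy)propyl]phenol | COc1cc(CCCO[Si](C(C)C)(C(C)C)C(C)C)ccc1O | intermediate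
4 | (triisopropylsilyloxy)acetaldehyde | O=CCO[Si](C(C)C)(C(C)C)C(C)C | starting material
5 | rac-2-[1-hydroxy-2-(triisopropylsilyloxy)ethyl]-6-methoxy-4-[3-(triisopropylsilyloxy)propyl]phenol | COc1cc(CCCO[Si](C(C)C)(C(C)C)C(C)C)cc(C(O)CO[Si](C(C)C)(C(C)C)C(C)C)c1O | intermediate
6 | rac-2-methoxy-6-[1-(4-methylphenylsulfonyl)-2-(triisopropylsilyloxy)ethyl]-4-[3-(triisopropylsilyloxy)propyl]phenol | COc1cc(CCCO[Si](C(C)C)(C(C)C)C(C)C)cc(C(CO[Si](C(C)C)(C(C)C)C(C)C)S(=O)(=O)c2ccc(C)cc2)c1O | intermediate
7 | (S)-α-hydroxy-γ-butyrolactone | O=C1OCC[C@@H]1O | starting material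
8 | (3S)-3-(benzyloxy)oxolan-2-one | O=C1OCC[C@@H]1OCc1ccccc1 | intermediate
9 | 1-[(1S)-1-(benzyloxy)-3-hydroxypropyl]cyclopropan-1-ol | OCC[C@H](OCc1ccccc1)C1(O)CC1 | intermediate
10 | (S)-bis(triethylsilyl) ether of 9 | CC[Si](CC)(CC)OCC[C@H](OCc1ccccc1)C1(O[Si](CC)(CC)CC)CC1 | intermediate
11 | (3S)-3-(benzyloxy)-3-[1-(triethylsilyloxy)cyclopropyl]propanal | O=CC[C@H](OCc1ccccc1)C1(O[Si](CC)(CC)CC)CC1 | intermediate
12 | (4S)-4-(benzyloxy)-1-chloro-4-[1-(triethylsilyloxy)cyclopropyl]butan-2-ol | ClCC(O)C[C@H](OCc1ccccc1)C1(O[Si](CC)(CC)CC)CC1 | intermediate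
13 | (4S)-4-(benzyloxy)-1-chloro-4-[1-(triethylsilyloxy)cyclopropyl]butan-2-one | ClCC(=O)C[C@H](OCc1ccccc1)C1(O[Si](CC)(CC)CC)CC1 | intermediate
14 | quinidine or quinine (configuration of the alkaloid not encoded in the SMILES of 14, 15 and F1) | COc1ccc2nccc(C(C3CC4CCN3CC4C=C)O)c2c1 | starting material
15 | N-{(4S)-4-(benzyloxy)-2-oxo-4-[1-(triethylsilyloxy)cyclopropyl]butyl}quinidinium or -quininium chloride | COc1ccc2nccc(C(C3CC4CC[N+]3(CC(=O)C[C@H](OCc5ccccc5)C5(O[Si](CC)(CC)CC)CC5)CC4C=C)O)c2c1.[Cl-] | intermediate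
16 | o-quinone methide from 6 | COC1=CC(CCCO[Si](C(C)C)(C(C)C)C(C)C)=CC(=CCO[Si](C(C)C)(C(C)C)C(C)C)C1=O | intermediate
17 | (3S)-3-(benzyloxy)-1-DHB-3-[1-(triethylsilyloxy)cyclopropyl]propan-1-one | COc1cc(CCCO[Si](C(C)C)(C(C)C)C(C)C)cc2c1O[C@H](C(=O)C[C@H](OCc1ccccc1)C1(O[Si](CC)(CC)CC)CC1)[C@H]2CO[Si](C(C)C)(C(C)C)C(C)C | intermediate
18 | trichlorotitanium homoenolate of 17 | COc1cc(CCCO[Si](C(C)C)(C(C)C)C(C)C)cc2c1O[C@H](C(=O)C[C@H](OCc1ccccc1)C(=O)CC[Ti](Cl)(Cl)Cl)[C@H]2CO[Si](C(C)C)(C(C)C)C(C)C | intermediate
19 | (2S,4S)-2-(benzyloxy)-4-DHB-4-hydroxycyclohexan-1-one | COc1cc(CCCO[Si](C(C)C)(C(C)C)C(C)C)cc2c1O[C@H]([C@]1(O)CCC(=O)[C@@H](OCc3ccccc3)C1)[C@H]2CO[Si](C(C)C)(C(C)C)C(C)C | intermediate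
20 | (2S,4S)-4-DHB-2,4-dihydroxycyclohexan-1-one | COc1cc(CCCO[Si](C(C)C)(C(C)C)C(C)C)cc2c1O[C@H]([C@]1(O)CCC(=O)[C@@H](O)C1)[C@H]2CO[Si](C(C)C)(C(C)C)C(C)C | intermediate
21 | (1S,3S,4S)-1-DHB-cyclohexane-1,3,4-triol | COc1cc(CCCO[Si](C(C)C)(C(C)C)C(C)C)cc2c1O[C@H]([C@]1(O)CC[C@H](O)[C@@H](O)C1)[C@H]2CO[Si](C(C)C)(C(C)C)C(C)C | intermediate
22 | 1',3'-O-phenylboronate of 21 | COc1cc(CCCO[Si](C(C)C)(C(C)C)C(C)C)cc2c1O[C@H]([C@]1(OB(c3ccccc3)O4)CC[C@H](O)[C@@H]4C1)[C@H]2CO[Si](C(C)C)(C(C)C)C(C)C | intermediate
23 | 4'-O-methyl 1',3'-O-phenylboronate | COc1cc(CCCO[Si](C(C)C)(C(C)C)C(C)C)cc2c1O[C@H]([C@]1(OB(c3ccccc3)O4)CC[C@H](OC)[C@@H]4C1)[C@H]2CO[Si](C(C)C)(C(C)C)C(C)C | intermediate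
24 | bis-TIPS ether of the target | COc1cc(CCCO[Si](C(C)C)(C(C)C)C(C)C)cc2c1O[C@H]([C@]1(O)CC[C@H](OC)[C@@H](O)C1)[C@H]2CO[Si](C(C)C)(C(C)C)C(C)C | intermediate
25 | target | COc1cc(CCCO)cc2c1O[C@H]([C@]1(O)CC[C@H](OC)[C@@H](O)C1)[C@H]2CO | target

**Step count**

Total: 15 steps. Longest linear sequence: 12 steps (7 to 25, steps 4–15).

**Steps most likely to fail**

Step 11 (homoenolate ring closure). The homoenolate may be protonated to the ethyl ketone or revert to the cyclopropanolate before it reaches the hindered C1' ketone. The Lewis acid may trigger loss of benzyl alcohol or of a silyl ether. Titanium may also chelate O1 instead of the benzyl ether and erode the facial selectivity at C1'. The fallback builds ring C on the dihydrobenzofuran by known reactions and needs no cyclopropane; it sets out from sulfone 6 and returns at 24. Sulfone 6 is annulated, as in step 10, with the quinidinium or quininium salt of 2-bromo-N-methoxy-N-methylacetamide F1 (alkaloid selected for the (2S,3R) product; Cs2CO3, CH2Cl2) to the trans Weinreb amide F2. But-3-enylmagnesium bromide converts F2 into the butenyl ketone F3. Allylmagnesium bromide, added under Cram chelate control through O1 (attack anti to C3), should give the (1'S) dienyl carbinol F4. Ring-closing metathesis with the second-generation Grubbs catalyst gives the cyclohexenol F5. The homoallylic hydroxyl directs epoxidation with VO(acac)2 and t-BuOOH to the syn epoxy alcohol F6. Acid-catalysed methanolysis (camphorsulfonic acid, MeOH) opens F6 trans-diaxially at C4', the carbon distal to the C1' oxygen, and gives 24.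

Step 10 ([4+1] annulation). The alkaloid leaving group may give poor facial selectivity at C3 with an alkyl-substituted o-quinone methide, and a slow, bulky ylide may let the o-quinone methide tautomerise to the styryl silyl ether before it is trapped. The fallback sets out from 13 and 6 and returns at 17. Chloroketone 13 is converted with tetrahydrothiophene (NaI cat., acetone) into the thiolanium salt F7. Its small sulfonium ylide undergoes the known Cs2CO3-mediated annulation with 2-(1-tosylalkyl)phenols, and with 6 it gives 17 together with its (2R,3S) trans isomer F8. The two differ as diastereomers through C3' and are separated by chromatography.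

Step 2 (ortho-hydroxyalkylation). The enolisable aldehyde may self-condense on the basic magnesium phenoxide, and the salicyl alcohol may react on to a bis-aryl methane. The fallback introduces the two carbons one at a time; it sets out from 3 and returns at 5. Phenol 3 is ortho-formylated (MgCl2, Et3N, paraformaldehyde, MeCN, reflux) to the salicylaldehyde F9. Wittig methylenation (Ph3P=CH2, THF) gives the vinylphenol F10, and dihydroxylation (OsO4 cat., N-methylmorpholine N-oxide) gives the diol F11. Silylation of the primary hydroxyl (TIPSCl, imidazole; K2CO3, MeOH to free any silylated phenol) gives 5.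

**Further compounds**

F1 | step 11 | N-[2-(methoxy(methyl)amino)-2-oxoethyl]quinidinium or -quininium bromide | COc1ccc2nccc(C(C3CC4CC[N+]3(CC(=O)N(C)OC)CC4C=C)O)c2c1.[Br-]
F2 | step 11 | (2S,3R)-N,7-dimethoxy-N-methyl-3-[(triisopropylsilyloxy)methyl]-5-[3-(triisopropylsilyloxy)propyl]-2,3-dihydro-1-benzofuran-2-carboxamide | COc1cc(CCCO[Si](C(C)C)(C(C)C)C(C)C)cc2c1O[C@H](C(=O)N(C)OC)[C@H]2CO[Si](C(C)C)(C(C)C)C(C)C
F3 | step 11 | 1-DHB-pent-4-en-1-one | COc1cc(CCCO[Si](C(C)C)(C(C)C)C(C)C)cc2c1O[C@H](C(=O)CCC=C)[C@H]2CO[Si](C(C)C)(C(C)C)C(C)C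
F4 | step 11 | (4S)-4-DHB-octa-1,7-dien-4-ol | COc1cc(CCCO[Si](C(C)C)(C(C)C)C(C)C)cc2c1O[C@H]([C@@](O)(CC=C)CCC=C)[C@H]2CO[Si](C(C)C)(C(C)C)C(C)C
F5 | step 11 | (1S)-1-DHB-cyclohex-3-en-1-ol | COc1cc(CCCO[Si](C(C)C)(C(C)C)C(C)C)cc2c1O[C@H]([C@]1(O)CCC=CC1)[C@H]2CO[Si](C(C)C)(C(C)C)C(C)C
F6 | step 11 | (1'S)-1-DHB-3,4-epoxycyclohexan-1-ol with the epoxide syn to the hydroxyl | COc1cc(CCCO[Si](C(C)C)(C(C)C)C(C)C)cc2c1O[C@H]([C@]1(O)CC[C@H]3O[C@H]3C1)[C@H]2CO[Si](C(C)C)(C(C)C)C(C)C
F7 | step 10 | 1-{(4S)-4-(benzyloxy)-2-oxo-4-[1-(triethylsilyloxy)cyclopropyl]butyl}thiolanium chloride | O=C(C[S+]1CCCC1)C[C@H](OCc1ccccc1)C1(O[Si](CC)(CC)CC)CC1.[Cl-]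
F8 | step 10 | (2R,3S) trans isomer of 17 | COc1cc(CCCO[Si](C(C)C)(C(C)C)C(C)C)cc2c1O[C@@H](C(=O)C[C@H](OCc1ccccc1)C1(O[Si](CC)(CC)CC)CC1)[C@@H]2CO[Si](C(C)C)(C(C)C)C(C)C
F9 | step 2 | 2-hydroxy-3-methoxy-5-[3-(triisopropylsilyloxy)propyl]benzaldehyde | COc1cc(CCCO[Si](C(C)C)(C(C)C)C(C)C)cc(C=O)c1O
F10 | step 2 | 2-ethenyl-6-methoxy-4-[3-(triisopropylsilyloxy)propyl]phenol | COc1cc(CCCO[Si](C(C)C)(C(C)C)C(C)C)cc(C=C)c1O
F11 | step 2 | rac-1-{2-hydroxy-3-methoxy-5-[3-(triisopropylsilyloxy)propyl]phenyl}ethane-1,2-diol | COc1cc(CCCO[Si](C(C)C)(C(C)C)C(C)C)cc(C(O)CO)c1O
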